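**Plan**

- Target numbering: quinone ring C1–C4 (side chain on C2), ring fusion C4a/C8a, carbinol carbon C1'. The retrosynthesis cuts the butanoate C–O bond, then the C1 oxygen (back to a 1‑naphthol), then C4–C4a and C2–C3 together, then C2–C4 (acetyl), C1–C8a (aryl–alkyne) and C2–C1' (alkyne–carbinol).
- Enabling feature: C1, C2, C3 and C4 are a four‑carbon chain that can hang from C8a of the hydroquinone bis‑silyl ether ring as an aryl dienylketene and close on the unsubstituted ortho carbon C4a. The benzenoid ring C4a–C8a is bought; the quinone ring is the only ring made.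
- Forward order: C2–C1' (acetylide and Weinreb amide), C1–C8a (Sonogashira), trans‑hydrostannation to fix the alkene, C2–C4 (acetylation), diazo transfer at C3, photochemical ring closure, oxidation to the quinone, desilylation, butanoylation.
- Stereochemistry: C1' (R) is set by Noyori transfer hydrogenation of the ynone with the (R,R)‑TsDPEN ruthenium catalyst, and none of its four bonds is broken afterwards. The alkene geometry needed for ring closure comes from the hydroxyl‑directed trans‑hydrostannation.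

Key step: step 11

Abbreviations: TBS = tert‑butyldimethylsilyl, TBSO = tert‑butyldimethylsilyloxy, CDI = 1,1'‑carbonyldiimidazole, DCC = N,N'‑dicyclohexylcarbodiimide.
Remark: the 5,8‑dihydroxy‑1,4‑naphthoquinone core equilibrates rapidly between its naphthazarin tautomers; the drawn form with the side chain on the quinone ring is taken as the target.

**Route**

Step 1
Reactants: 1 bromohydroquinone (2‑bromobenzene‑1,4‑diol); 2 tert‑butyldimethylsilyl chloride
Product: 3 2‑bromo‑1,4‑bis(TBSO)benzene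
Conditions: TBSCl (2.4 equiv), imidazole, DMF, rt
Reagents that add atoms: tert‑butyldimethylsilyl chloride (2), CC(C)(C)[Si](C)(C)Cl
Why: Imidazole‑promoted silylation of both phenols is routine, and the aryl silyl ethers should survive the later organolithium, amine and photochemical steps yet leave under HF.

Step 2
Reactants: 4 4‑methylpent‑3‑enoic acid; 5 N,O‑dimethylhydroxylamine hydrochloride
Product: 7 N‑methoxy‑N,4‑dimethylpent‑3‑enamide, via 1‑(4‑methylpent‑3‑enoyl)imidazole 6 (not isolated)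
Conditions: CDI, CH2Cl2, rt; then MeNHOMe·HCl, rt
Reagents that add atoms: N,O‑dimethylhydroxylamine hydrochloride (5), CNOC.Cl
Why: Amidation through the acyl imidazole needs neither an acid chloride nor a strong base, so the β,γ‑alkene should stay out of conjugation.

Step 3
Reactants: 7 N‑methoxy‑N,4‑dimethylpent‑3‑enamide; 8 ethynyltrimethylsilane
Product: 10 6‑methyl‑1‑(trimethylsilyl)hept‑5‑en‑1‑yn‑3‑one, via lithium (trimethylsilyl)acetylide 9 (not isolated)
Conditions: 8, n‑BuLi, THF, −78 °C; then 7, −78 to −20 °C; cold aq NH4Cl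
Reagents that add atoms: ethynyltrimethylsilane (8), C#C[Si](C)(C)C
Why: Weinreb ketone synthesis: the acetylide adds once and the chelated tetrahedral adduct persists until the cold quench, which also limits enolization of the doubly activated CH2.

Step 4
Reactants: 10 6‑methyl‑1‑(trimethylsilyl)hept‑5‑en‑1‑yn‑3‑one
Product: 11 (R)‑6‑methyl‑1‑(trimethylsilyl)hept‑5‑en‑1‑yn‑3‑ol
Conditions: Ru[(R,R)‑TsNCHPhCHPhNH](p‑cymene) (1 mol %, preformed from RuCl[(R,R)‑TsDPEN](p‑cymene) and KOH), i‑PrOH, rt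
Reagents that add atoms: none
Why: Noyori asymmetric transfer hydrogenation of an alkynyl ketone: the alkynyl group takes the place of the aryl group of acetophenone in the CH/π‑controlled transition state, so the (R,R) catalyst should deliver hydride to the face that gives the (R)‑carbinol, and the base‑free amido complex should not isomerize the β,γ‑unsaturated ketone.

Step 5
Reactants: 11 (R)‑6‑methyl‑1‑(trimethylsilyl)hept‑5‑en‑1‑yn‑3‑ol
Product: 12 (R)‑6‑methylhept‑5‑en‑1‑yn‑3‑ol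
Conditions: K2CO3 (cat.), MeOH, 0 °C to rt
Reagents that add atoms: none
Why: Carbonate‑catalysed methanolysis of the C(sp)–Si bond (protodesilylation) is selective for the alkynylsilane and is placed before the base‑sensitive aryl silyl ethers are introduced.

Step 6
Reactants: 12 (R)‑6‑methylhept‑5‑en‑1‑yn‑3‑ol; 3 2‑bromo‑1,4‑bis(TBSO)benzene
Product: 13 (R)‑1‑[2,5‑bis(TBSO)phenyl]‑6‑methylhept‑5‑en‑1‑yn‑3‑ol
Conditions: Pd(PhCN)2Cl2 (3 mol %), [HP(t‑Bu)3]BF4 (6 mol %), CuI (2 mol %), i‑Pr2NH, dioxane, rt to 40 °C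
Reagents that add atoms: 2‑bromo‑1,4‑bis(TBSO)benzene (3), CC(C)(C)[Si](C)(C)Oc1ccc(O[Si](C)(C)C(C)(C)C)c(Br)c1
Why: Sonogashira coupling: the bulky electron‑rich phosphine lets zerovalent palladium insert into the electron‑rich, ortho‑substituted aryl bromide near room temperature, and the free carbinol, prenyl alkene and aryl silyl ethers are inert to the amine medium.

Step 7
Reactants: 13 (R)‑1‑[2,5‑bis(TBSO)phenyl]‑6‑methylhept‑5‑en‑1‑yn‑3‑ol; 14 tributyltin hydride
Product: 15 (R,Z)‑1‑[2,5‑bis(TBSO)phenyl]‑6‑methyl‑2‑(tributylstannyl)hepta‑1,5‑dien‑3‑ol (tin cis to the aryl group)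
Conditions: [(C5Me5)RuCl]4 (1.5 mol %), Bu3SnH (1.1 equiv, slow addition), CH2Cl2, rt
Reagents that add atoms: tributyltin hydride (14), CCCC[SnH](CCCC)CCCC
Why: Ruthenium‑catalysed hydroxyl‑directed trans‑hydrostannation: hydrogen bonding of the propargylic OH to the Ru–Cl unit steers tin to the alkyne carbon next to the carbinol and H and Sn add to opposite faces, so the aryl group ends trans to the carbinol carbon and cis to tin.

Step 8
Reactants: 15 the hydroxy stannane; 16 tert‑butyldimethylsilyl trifluoromethanesulfonate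
Product: 17 (R,Z)‑tributyl{1‑[2,5‑bis(TBSO)phenyl]‑3‑(TBSO)‑6‑methylhepta‑1,5‑dien‑2‑yl}stannane
Conditions: TBSOTf, 2,6‑lutidine, CH2Cl2, −78 to 0 °C
Reagents that add atoms: tert‑butyldimethylsilyl trifluoromethanesulfonate (16), CC(C)(C)[Si](C)(C)OS(=O)(=O)C(F)(F)F
Why: Silyl triflate with a hindered pyridine base is the standard silylation of a crowded secondary alcohol, and the buffered cold medium should avoid protodestannylation.

Step 9
Reactants: 17 the silylated alkenylstannane; 18 N‑methoxy‑N‑methylacetamide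
Product: 20 (R,Z)‑3‑[2,5‑bis(TBSO)benzylidene]‑4‑(TBSO)‑7‑methyloct‑6‑en‑2‑one (aryl cis to the acetyl group), via alkenyllithium 19 (not isolated)
Conditions: MeLi (1.05 equiv), THF, −78 °C; then 18, −78 to −20 °C; aq NH4Cl
Reagents that add atoms: N‑methoxy‑N‑methylacetamide (18), CC(=O)N(C)OC
Why: Tin–lithium exchange proceeds with retention of alkene geometry and the alkenyllithium adds once to the Weinreb amide (Weinreb ketone synthesis), forming the C2–C4 bond while the silyl ethers are inert to MeLi at −78 °C.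

Step 10
Reactants: 20 the methyl enone; 21 2,2,2‑trifluoroethyl trifluoroacetate; 22 4‑acetamidobenzenesulfonyl azide
Product: 24 (R,Z)‑1‑diazo‑3‑[2,5‑bis(TBSO)benzylidene]‑4‑(TBSO)‑7‑methyloct‑6‑en‑2‑one, via trifluoroacetyl diketone 23 (not isolated)
Conditions: LiN(SiMe3)2 (1.1 equiv), THF, −78 °C; CF3CO2CH2CF3; extractive work‑up; then 22, Et3N, H2O (1 equiv), MeCN, rt
Reagents that add atoms: 4‑acetamidobenzenesulfonyl azide (22), CC(=O)Nc1ccc(cc1)S(=O)(=O)N=[N+]=[N-]
Why: Detrifluoroacetylative (Regitz‑type) diazo transfer: kinetic deprotonation at the only enolizable position (the methyl group) and Claisen trifluoroacetylation give an activated 1,3‑diketone that accepts the diazo group and loses the trifluoroacetyl group as the sulfonamide, a method established for α,β‑unsaturated methyl ketones that avoids diazomethane and its dipolar cycloaddition to the enone.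

Step 11
Reactants: 24 the (Z)‑diazo enone
Product: 27 (R)‑3‑[1‑(TBSO)‑4‑methylpent‑3‑enyl]‑5,8‑bis(TBSO)naphthalen‑1‑ol, via aryl dienylketene 25 (not isolated), via 8aH‑naphthalen‑1‑one keto tautomer 26 (not isolated)
Conditions: hν (365 nm), degassed dry toluene (0.01 M), rt; then 80 °C in the dark
Reagents that add atoms: none
Why: Proposed new method: excitation of 24 expels N2 with a 1,2‑shift of the alkenyl group from the carbonyl carbon to the diazo carbon (new C2–C3 bond, target numbering), giving ketene 25 with the aryl ring cis to the ketene‑bearing carbon; the closest known reaction types are the photochemical Wolff rearrangement of α,β‑unsaturated α'‑diazo ketones to vinylketenes and the closure of aryl dienylketenes to 1‑naphthols in Stobbe‑type anhydride cyclizations and 4‑arylcyclobutenone ring expansions, which have not been joined on a (Z)‑β‑aryl diazo enone. The six‑membered carbocycle closes by a thermal disrotatory 6π‑electrocyclization across the ketene C=C, the C2=C1 alkene and the C8a=C4a bond of the arene (new C4–C4a bond), and keto tautomer 26 then enolizes to the aromatic naphthol. No permanent stereocentre is created, since the sp3 ring‑fusion C–H of 26 is erased on tautomerization, and the C1' centre is neither part of the reacting π system nor exposed to acid or base, so it should be carried through unchanged. The step needs the aryl‑cis alkene geometry and closure at the one unsubstituted ortho carbon: the geometry is fixed in step 7 and kept through steps 8 to 10, and the other ortho position carries a silyloxy group. Metal‑free generation at high dilution should suppress carbenoid cyclopropanation of the prenyl alkene and ketene dimerization, and the final warming lets any cyclobutenone or aryl‑trans ketene return through reversible 4π ring opening to the reactive isomer.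

Step 12
Reactants: 27 the naphthol; 28 potassium nitrosodisulfonate
Product: 29 (R)‑2‑[1‑(TBSO)‑4‑methylpent‑3‑enyl]‑5,8‑bis(TBSO)naphthalene‑1,4‑dione
Conditions: (KSO3)2NO (2.5 equiv), KH2PO4 buffer, acetone/H2O, 0 °C to rt
Reagents that add atoms: potassium nitrosodisulfonate (28), [K+].[K+].[O-]S(=O)(=O)N([O])S(=O)(=O)[O-]
Why: Teuber oxidation: the nitroxide radical abstracts the phenolic hydrogen and a second equivalent adds at the free para carbon (C1 of the target), giving the 1,4‑quinone after loss of imidodisulfonate, while the silyl ethers shield the other ring and tolerate the near‑neutral buffer.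

Step 13
Reactants: 29 the tris‑silylated quinone
Product: 30 shikonin, (R)‑5,8‑dihydroxy‑2‑(1‑hydroxy‑4‑methylpent‑3‑enyl)naphthalene‑1,4‑dione
Conditions: HF·pyridine, pyridine, THF, 0 °C to rt
Reagents that add atoms: none
Why: Fluoride‑driven Si–O cleavage (HF·pyridine desilylation) removes the two aryl and the one alkyl silyl ether without base, which would deprotonate the naphthazarin or the vinylogously acidic C1'–H, and no bond to the stereocentre is broken.

Step 14
Reactants: 30 shikonin; 31 butanoic acid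
Product: 33 butylshikonin, (R)‑1‑(5,8‑dihydroxy‑1,4‑dioxo‑1,4‑dihydronaphthalen‑2‑yl)‑4‑methylpent‑3‑enyl butanoate, via O‑butanoyl‑N,N'‑dicyclohexylisourea 32 (not isolated)
Conditions: butanoic acid, DCC, DMAP (cat.), CH2Cl2, 0 °C to rt
Reagents that add atoms: butanoic acid (31), CCCC(O)=O
Why: Steglich esterification: the two peri‑hydroxyls are locked in hydrogen bonds to the quinone carbonyls and are poor nucleophiles, so only the secondary alcohol is acylated, with retention because the C1'–O bond stays intact.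

**Compound list**

1 | bromohydroquinone (2‑bromobenzene‑1,4‑diol) | Oc1ccc(O)c(Br)c1 | starting material
2 | tert‑butyldimethylsilyl chloride | CC(C)(C)[Si](C)(C)Cl | starting material
3 | 2‑bromo‑1,4‑bis(TBSO)benzene | CC(C)(C)[Si](C)(C)Oc1ccc(O[Si](C)(C)C(C)(C)C)c(Br)c1 | intermediate
4 | 4‑methylpent‑3‑enoic acid | CC(C)=CCC(O)=O | starting material
5 | N,O‑dimethylhydroxylamine hydrochloride | CNOC.Cl | starting material
6 | 1‑(4‑methylpent‑3‑enoyl)imidazole | CC(C)=CCC(=O)n1ccnc1 | intermediate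
7 | N‑methoxy‑N,4‑dimethylpent‑3‑enamide | CC(C)=CCC(=O)N(C)OC | intermediate
8 | ethynyltrimethylsilane | C#C[Si](C)(C)C | starting material
9 | lithium (trimethylsilyl)acetylide | [Li]C#C[Si](C)(C)C | intermediate
10 | 6‑methyl‑1‑(trimethylsilyl)hept‑5‑en‑1‑yn‑3‑one | CC(C)=CCC(=O)C#C[Si](C)(C)C | intermediate
11 | (R)‑6‑methyl‑1‑(trimethylsilyl)hept‑5‑en‑1‑yn‑3‑ol | C[Si](C)(C)C#C[C@H](O)CC=C(C)C | intermediate
12 | (R)‑6‑methylhept‑5‑en‑1‑yn‑3‑ol | C#C[C@H](O)CC=C(C)C | intermediate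
13 | (R)‑1‑[2,5‑bis(TBSO)phenyl]‑6‑methylhept‑5‑en‑1‑yn‑3‑ol | O[C@H](CC=C(C)C)C#Cc1cc(O[Si](C)(C)C(C)(C)C)ccc1O[Si](C)(C)C(C)(C)C | intermediate
14 | tributyltin hydride | CCCC[SnH](CCCC)CCCC | starting material
15 | (R,Z)‑1‑[2,5‑bis(TBSO)phenyl]‑6‑methyl‑2‑(tributylstannyl)hepta‑1,5‑dien‑3‑ol | O[C@H](CC=C(C)C)/C(=C/c1cc(O[Si](C)(C)C(C)(C)C)ccc1O[Si](C)(C)C(C)(C)C)[Sn](CCCC)(CCCC)CCCC | intermediate
16 | tert‑butyldimethylsilyl trifluoromethanesulfonate | CC(C)(C)[Si](C)(C)OS(=O)(=O)C(F)(F)F | starting material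
17 | (R,Z)‑tributyl{1‑[2,5‑bis(TBSO)phenyl]‑3‑(TBSO)‑6‑methylhepta‑1,5‑dien‑2‑yl}stannane | CC(C)(C)[Si](C)(C)O[C@H](CC=C(C)C)/C(=C/c1cc(O[Si](C)(C)C(C)(C)C)ccc1O[Si](C)(C)C(C)(C)C)[Sn](CCCC)(CCCC)CCCC | intermediate
18 | N‑methoxy‑N‑methylacetamide | CC(=O)N(C)OC | starting material
19 | (R,E)‑{1‑[2,5‑bis(TBSO)phenyl]‑3‑(TBSO)‑6‑methylhepta‑1,5‑dien‑2‑yl}lithium (lithium cis to the aryl group) | CC(C)(C)[Si](C)(C)O[C@H](CC=C(C)C)/C([Li])=C/c1cc(O[Si](C)(C)C(C)(C)C)ccc1O[Si](C)(C)C(C)(C)C | intermediate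
20 | (R,Z)‑3‑[2,5‑bis(TBSO)benzylidene]‑4‑(TBSO)‑7‑methyloct‑6‑en‑2‑one | CC(=O)/C(=C\c1cc(O[Si](C)(C)C(C)(C)C)ccc1O[Si](C)(C)C(C)(C)C)[C@H](O[Si](C)(C)C(C)(C)C)CC=C(C)C | intermediate
21 | 2,2,2‑trifluoroethyl trifluoroacetate | FC(F)(F)COC(=O)C(F)(F)F | starting material
22 | 4‑acetamidobenzenesulfonyl azide | CC(=O)Nc1ccc(cc1)S(=O)(=O)N=[N+]=[N-] | starting material
23 | (R,Z)‑5‑[2,5‑bis(TBSO)benzylidene]‑6‑(TBSO)‑1,1,1‑trifluoro‑9‑methyldec‑8‑ene‑2,4‑dione | O=C(CC(=O)C(F)(F)F)/C(=C\c1cc(O[Si](C)(C)C(C)(C)C)ccc1O[Si](C)(C)C(C)(C)C)[C@H](O[Si](C)(C)C(C)(C)C)CC=C(C)C | intermediate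
24 | (R,Z)‑1‑diazo‑3‑[2,5‑bis(TBSO)benzylidene]‑4‑(TBSO)‑7‑methyloct‑6‑en‑2‑one | [N-]=[N+]=CC(=O)/C(=C\c1cc(O[Si](C)(C)C(C)(C)C)ccc1O[Si](C)(C)C(C)(C)C)[C@H](O[Si](C)(C)C(C)(C)C)CC=C(C)C | intermediate
25 | (R,E)‑3‑[2,5‑bis(TBSO)benzylidene]‑4‑(TBSO)‑7‑methylocta‑1,6‑dien‑1‑one (ketene; aryl cis to the ketene‑bearing carbon) | O=C=C/C(=C\c1cc(O[Si](C)(C)C(C)(C)C)ccc1O[Si](C)(C)C(C)(C)C)[C@H](O[Si](C)(C)C(C)(C)C)CC=C(C)C | intermediate
26 | 3‑[(R)‑1‑(TBSO)‑4‑methylpent‑3‑enyl]‑5,8‑bis(TBSO)naphthalen‑1(8aH)‑one (both C8a epimers) | O=C1C=C([C@H](O[Si](C)(C)C(C)(C)C)CC=C(C)C)C=C2C(O[Si](C)(C)C(C)(C)C)=CC=C(O[Si](C)(C)C(C)(C)C)C12 | intermediate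
27 | (R)‑3‑[1‑(TBSO)‑4‑methylpent‑3‑enyl]‑5,8‑bis(TBSO)naphthalen‑1‑ol | CC(C)(C)[Si](C)(C)O[C@H](CC=C(C)C)c1cc(O)c2c(O[Si](C)(C)C(C)(C)C)ccc(O[Si](C)(C)C(C)(C)C)c2c1 | intermediate
28 | potassium nitrosodisulfonate | [K+].[K+].[O-]S(=O)(=O)N([O])S(=O)(=O)[O-] | starting material
29 | (R)‑2‑[1‑(TBSO)‑4‑methylpent‑3‑enyl]‑5,8‑bis(TBSO)naphthalene‑1,4‑dione | CC(C)(C)[Si](C)(C)O[C@H](CC=C(C)C)C1=CC(=O)c2c(O[Si](C)(C)C(C)(C)C)ccc(O[Si](C)(C)C(C)(C)C)c2C1=O | intermediate
30 | shikonin, (R)‑5,8‑dihydroxy‑2‑(1‑hydroxy‑4‑methylpent‑3‑enyl)naphthalene‑1,4‑dione | O[C@H](CC=C(C)C)C1=CC(=O)c2c(O)ccc(O)c2C1=O | intermediate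
31 | butanoic acid | CCCC(O)=O | starting material
32 | O‑butanoyl‑N,N'‑dicyclohexylisourea | CCCC(=O)OC(=NC1CCCCC1)NC1CCCCC1 | intermediate
33 | butylshikonin, (R)‑1‑(5,8‑dihydroxy‑1,4‑dioxo‑1,4‑dihydronaphthalen‑2‑yl)‑4‑methylpent‑3‑enyl butanoate | CCCC(=O)O[C@H](CC=C(C)C)C1=CC(=O)c2c(O)ccc(O)c2C1=O | target

**Step count and risks**

Total steps: 14. Longest linear sequence: 13 steps (from 4, steps 2 to 14).

Steps most likely to fail:

1. Step 11. The styrenyl double bond may photoisomerize before nitrogen is lost, the ketene may be captured by the prenyl alkene in an intramolecular [2+2] cycloaddition, or it may dimerize; each would divert material from the electrocyclization. Fallback from 17 to 27: the same aryl dienylketene would be generated from a carboxylic acid, as in the classical Stobbe‑type naphthol closure, with no diazo compound. Stannane 17 is lithiated (MeLi, THF, −78 °C) and the alkenyllithium 19 is opened onto ethylene oxide (BF3·OEt2, −78 °C) to give (R,E)‑3‑[2,5‑bis(TBSO)benzylidene]‑4‑(TBSO)‑7‑methyloct‑6‑en‑1‑ol F1. Dess–Martin oxidation should give (R,E)‑3‑[2,5‑bis(TBSO)benzylidene]‑4‑(TBSO)‑7‑methyloct‑6‑enal F2, and Pinnick oxidation (NaClO2, NaH2PO4, 2‑methyl‑2‑butene) the acid (R,E)‑3‑[2,5‑bis(TBSO)benzylidene]‑4‑(TBSO)‑7‑methyloct‑6‑enoic acid F3. Heating F3 with Ac2O and NaOAc forms the mixed anhydride, eliminates to the ketene and closes the ring to (R)‑3‑[1‑(TBSO)‑4‑methylpent‑3‑enyl]‑5,8‑bis(TBSO)naphthalen‑1‑yl acetate F4. Reductive removal of the acetate with i‑Bu2AlH at −78 °C leaves the silyl ethers in place and returns to naphthol 27.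

2. Step 7. The bulky ortho‑silyloxyaryl group may hamper alkyne binding at ruthenium or bind the metal through the arene, eroding regio‑ and trans‑selectivity or stalling the catalyst. Fallback from 13 to 20: an O‑directed free‑radical hydrostannation (Ph3SnH, cat. Et3B, trace air, toluene, rt) places tin on the carbon next to the carbinol, because stannyl radical addition there leaves an aryl‑stabilized vinyl radical that is quenched anti to tin. This should give (R,Z)‑1‑[2,5‑bis(TBSO)phenyl]‑6‑methyl‑2‑(triphenylstannyl)hepta‑1,5‑dien‑3‑ol F5. Iododestannylation (I2, CH2Cl2, 0 °C) with retention gives (R,Z)‑1‑[2,5‑bis(TBSO)phenyl]‑2‑iodo‑6‑methylhepta‑1,5‑dien‑3‑ol F6, and silylation (TBSOTf, 2,6‑lutidine) gives (R,Z)‑1‑[2,5‑bis(TBSO)phenyl]‑3‑(TBSO)‑2‑iodo‑6‑methylhepta‑1,5‑diene F7. Iodine–lithium exchange (t‑BuLi, 2 equiv, Et2O, −78 °C) forms alkenyllithium 19, which is acylated with 18 as in step 9 to reach methyl enone 20.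

3. Step 9. The crowded alkenyllithium may act as a base toward the acetamide instead of adding to it, so that protonation returns the destannylated alkene. Fallback from 17 to 20: the oxidation level of the electrophile is changed. Alkenyllithium 19 (from 17 and MeLi) is trapped with acetaldehyde at −78 °C, where addition should outrun proton transfer, to give (4R,E)‑3‑[2,5‑bis(TBSO)benzylidene]‑4‑(TBSO)‑7‑methyloct‑6‑en‑2‑ol F8 as a mixture of C2 epimers. Dess–Martin oxidation (NaHCO3, CH2Cl2) removes the new stereocentre and gives methyl enone 20.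

**Further compounds**

F1 | step 11 | (R,E)‑3‑[2,5‑bis(TBSO)benzylidene]‑4‑(TBSO)‑7‑methyloct‑6‑en‑1‑ol | OCC/C(=C\c1cc(O[Si](C)(C)C(C)(C)C)ccc1O[Si](C)(C)C(C)(C)C)[C@H](O[Si](C)(C)C(C)(C)C)CC=C(C)C
F2 | step 11 | (R,E)‑3‑[2,5‑bis(TBSO)benzylidene]‑4‑(TBSO)‑7‑methyloct‑6‑enal | O=CC/C(=C\c1cc(O[Si](C)(C)C(C)(C)C)ccc1O[Si](C)(C)C(C)(C)C)[C@H](O[Si](C)(C)C(C)(C)C)CC=C(C)C
F3 | step 11 | (R,E)‑3‑[2,5‑bis(TBSO)benzylidene]‑4‑(TBSO)‑7‑methyloct‑6‑enoic acid | OC(=O)C/C(=C\c1cc(O[Si](C)(C)C(C)(C)C)ccc1O[Si](C)(C)C(C)(C)C)[C@H](O[Si](C)(C)C(C)(C)C)CC=C(C)C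
F4 | step 11 | (R)‑3‑[1‑(TBSO)‑4‑methylpent‑3‑enyl]‑5,8‑bis(TBSO)naphthalen‑1‑yl acetate | CC(=O)Oc1cc([C@H](O[Si](C)(C)C(C)(C)C)CC=C(C)C)cc2c(O[Si](C)(C)C(C)(C)C)ccc(O[Si](C)(C)C(C)(C)C)c12
F5 | step 7 | (R,Z)‑1‑[2,5‑bis(TBSO)phenyl]‑6‑methyl‑2‑(triphenylstannyl)hepta‑1,5‑dien‑3‑ol | O[C@H](CC=C(C)C)/C(=C/c1cc(O[Si](C)(C)C(C)(C)C)ccc1O[Si](C)(C)C(C)(C)C)[Sn](c1ccccc1)(c1ccccc1)c1ccccc1
F6 | step 7 | (R,Z)‑1‑[2,5‑bis(TBSO)phenyl]‑2‑iodo‑6‑methylhepta‑1,5‑dien‑3‑ol | O[C@H](CC=C(C)C)/C(I)=C/c1cc(O[Si](C)(C)C(C)(C)C)ccc1O[Si](C)(C)C(C)(C)C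
F7 | step 7 | (R,Z)‑1‑[2,5‑bis(TBSO)phenyl]‑3‑(TBSO)‑2‑iodo‑6‑methylhepta‑1,5‑diene | CC(C)(C)[Si](C)(C)O[C@H](CC=C(C)C)/C(I)=C/c1cc(O[Si](C)(C)C(C)(C)C)ccc1O[Si](C)(C)C(C)(C)C
F8 | step 9 | (4R,E)‑3‑[2,5‑bis(TBSO)benzylidene]‑4‑(TBSO)‑7‑methyloct‑6‑en‑2‑ol (C2 epimers) | CC(O)/C(=C\c1cc(O[Si](C)(C)C(C)(C)C)ccc1O[Si](C)(C)C(C)(C)C)[C@H](O[Si](C)(C)C(C)(C)C)CC=C(C)C
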